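**Strategy**

The route rests on disconnecting ring B (the monobrominated phenoxy ring), whose only substituents are the ether oxygen on C1′ and bromine on the adjacent C2′. Both bonds are made in one operation by adding the phenoxide oxygen of ring A and an electrophilic bromine across the triple bond of benzyne, which delivers the hindered diaryl ether and its ortho bromine without a metal catalyst. The precursors are the potassium salt of commercial 2-bromo-6-methoxyphenol (ring A with its C6 bromine in place), 2-(trimethylsilyl)phenyl triflate and carbon tetrabromide. The ring A bromines at C3 and C5 are added afterwards, ortho and para to the temporarily freed C2 hydroxyl, which is then re-methylated.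

Key step: step 1

Numbering used: on ring A, C1 bears the ether oxygen, C2 the methoxy group, C3, C5 and C6 bromine, and C4 hydrogen. On ring B, C1′ bears the ether oxygen and C2′ bromine.

Remark on the chemistry: the target has no stereocentre and its diaryl ether axis is not expected to be configurationally stable, so it is treated as the achiral compound drawn and no stereocontrol is needed.

**Route**

Step 1
Reactants: 1 2-bromo-6-methoxyphenol; 2 2-(trimethylsilyl)phenyl trifluoromethanesulfonate; 3 carbon tetrabromide
Product: 7 1-bromo-2-(2-bromophenoxy)-3-methoxybenzene, via potassium 2-bromo-6-methoxyphenoxide 4 (not isolated), via benzyne 5 (not isolated), via 2-(2-bromo-6-methoxyphenoxy)phenylpotassium 6 (not isolated)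
Conditions: KH (1.0 equiv), THF, 0 °C; then 18-crown-6, spray-dried KF (3 equiv), 3 (3 equiv), slow addition of 2 (1.5 equiv), 0 °C → rt; then H2O
Reagents that add atoms: none
Why: Fluoride from KF/18-crown-6 attacks silicon of 2 and expels triflate to give benzyne 5; the oxygen of phenoxide 4 adds to the strained triple bond to give aryl anion 6, which attacks a bromine of 3 (halophilic substitution) and releases tribromomethanide. The closest known reaction type is the aryne nucleophile–electrophile three-component coupling, in which a heteroatom anion adds and the resulting aryl anion is halogenated by a polyhalomethane or another halogen donor, as in aryne amino- and thio-halogenation and in oxygen-anion additions to arynes followed by halogen trapping. No ring is closed and no stereocentre is formed. Benzyne is symmetrical, so the two new bonds must fall on adjacent carbons and no regiochemical question arises; O- over C-arylation is favoured because both ortho positions of 4 are substituted and the potassium/crown ether ion pair is loose. The selectivity that matters is bromine transfer over protonation of 6, secured by full deprotonation of the phenol with KH (only H2 is released), aprotic THF and excess 3, with 2 added slowly so that benzyne stays dilute relative to 4.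

Step 2
Reactants: 7 1-bromo-2-(2-bromophenoxy)-3-methoxybenzene
Product: 8 3-bromo-2-(2-bromophenoxy)phenol
Conditions: BBr3 (2 equiv), CH2Cl2, −78 °C → rt; then H2O
Reagents that add atoms: none
Why: Lewis acid-mediated aryl methyl ether cleavage (BBr3 demethylation): boron binds the methoxy oxygen and bromide attacks the methyl carbon by SN2, while the diaryl ether has no sp3 carbon to attack and the aryl bromides are inert.

Step 3
Reactants: 8 3-bromo-2-(2-bromophenoxy)phenol
Product: 9 3,4,6-tribromo-2-(2-bromophenoxy)phenol
Conditions: Br2 (2.05 equiv), AcOH, 10 °C → rt
Reagents that add atoms: bromine, BrBr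
Why: Electrophilic aromatic bromination directed by the free hydroxyl, the strongest activator present, to its one open ortho position (C6) and its para position (C4); the other ortho position carries the aryloxy group, the last ring A hydrogen is meta to OH between two bromines, and ring B is activated only by the shared ether oxygen and deactivated by its own bromine.

Step 4
Reactants: 9 3,4,6-tribromo-2-(2-bromophenoxy)phenol
Product: 10 1,2,5-tribromo-3-(2-bromophenoxy)-4-methoxybenzene (target)
Conditions: MeI (3 equiv), K2CO3, DMF, rt → 40 °C
Reagents that add atoms: iodomethane, CI
Why: Williamson ether synthesis; the acidic polybrominated phenol is fully ionised by carbonate and the small methyl electrophile can reach the flanked oxygen by SN2, with no other nucleophilic site in the molecule.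

**Compound list**

1 | 2-bromo-6-methoxyphenol | COc1cccc(Br)c1O | starting material
2 | 2-(trimethylsilyl)phenyl trifluoromethanesulfonate | C[Si](C)(C)c1ccccc1OS(=O)(=O)C(F)(F)F | starting material
3 | carbon tetrabromide | BrC(Br)(Br)Br | starting material
4 | potassium 2-bromo-6-methoxyphenoxide | COc1cccc(Br)c1[O-].[K+] | intermediate
5 | benzyne (1,2-didehydrobenzene) | C1=CC=CC#C1 | intermediate
6 | 2-(2-bromo-6-methoxyphenoxy)phenylpotassium | COc1cccc(Br)c1OC1=CC=CC=[C-]1.[K+] | intermediate
7 | 1-bromo-2-(2-bromophenoxy)-3-methoxybenzene | COc1cccc(Br)c1Oc1ccccc1Br | intermediate
8 | 3-bromo-2-(2-bromophenoxy)phenol | Oc1cccc(Br)c1Oc1ccccc1Br | intermediate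
9 | 3,4,6-tribromo-2-(2-bromophenoxy)phenol | Oc1c(Br)cc(Br)c(Br)c1Oc1ccccc1Br | intermediate
10 | 1,2,5-tribromo-3-(2-bromophenoxy)-4-methoxybenzene | COc1c(Br)cc(Br)c(Br)c1Oc1ccccc1Br | target

**Summary**

Total step count: 4
Longest linear sequence: 4 steps (1 → 7 → 8 → 9 → 10)

**Steps most likely to fail**

Step 1. Several processes could spoil the coupling:
- the aryl anion may be protonated before it abstracts bromine, leaving ring B without its bromine;
- the phenoxide may be brominated on its own ring by carbon tetrabromide;
- the phenoxide may be consumed by dibromocarbene formed from tribromomethanide;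
- the phenoxide may add through carbon instead of oxygen.

The fallback sets out from 1 and returns at 7, building the ether and the ring B bromine by stepwise known chemistry. SNAr of the potassium salt of 1 on 1-fluoro-2-nitrobenzene (K2CO3, DMF, 80 °C) should give 1-bromo-3-methoxy-2-(2-nitrophenoxy)benzene F1. Reduction with Fe/NH4Cl in EtOH/H2O, which spares aryl bromides, should give 2-(2-bromo-6-methoxyphenoxy)aniline F2. Diazotisation (NaNO2, aq HBr, 0 °C) to 2-(2-bromo-6-methoxyphenoxy)benzenediazonium bromide F3, followed by a Sandmeyer reaction with CuBr, would deliver 7. Pschorr-type closure to a dibenzofuran is not possible because both positions ortho to the ether oxygen on ring A are substituted.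

Step 3. Site control may be lost if bromination spills onto ring B para to the ether oxygen, or the reaction may stall after the first bromination and give mixtures. The fallback sets out from 7 and returns at 9, introducing the two bromines one at a time in a changed order of events. Para-bromination of the anisole with NBS (1.0 equiv) in MeCN should give 1,2-dibromo-3-(2-bromophenoxy)-4-methoxybenzene F4. BBr3 demethylation should then give 3,4-dibromo-2-(2-bromophenoxy)phenol F5. Its single open activated position, ortho to the hydroxyl, would be brominated with NBS (1.0 equiv) and catalytic i-Pr2NH in CH2Cl2 to reach 9.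

Step 4. O-alkylation of a phenoxide flanked by bromine and an aryloxy group may be slow and incomplete. The fallback sets out from 9 and returns at 10 by a Mitsunobu reaction with methanol (MeOH, PPh3, DIAD, THF, 0 °C → rt). It relies on the high acidity of the phenol and on a strongly activated methyl donor instead of carbonate-driven alkylation. It makes no new compound (F0).

Further compounds
F1 | step 1 | 1-bromo-3-methoxy-2-(2-nitrophenoxy)benzene | COc1cccc(Br)c1Oc1ccccc1[N+](=O)[O-]
F2 | step 1 | 2-(2-bromo-6-methoxyphenoxy)aniline | COc1cccc(Br)c1Oc1ccccc1N
F3 | step 1 | 2-(2-bromo-6-methoxyphenoxy)benzenediazonium bromide | COc1cccc(Br)c1Oc1ccccc1[N+]#N.[Br-]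
F4 | step 3 | 1,2-dibromo-3-(2-bromophenoxy)-4-methoxybenzene | COc1ccc(Br)c(Br)c1Oc1ccccc1Br
F5 | step 3 | 3,4-dibromo-2-(2-bromophenoxy)phenol | Oc1ccc(Br)c(Br)c1Oc1ccccc1Br
F0 | step 4 | none | none
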